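**Retrosynthetic overview**
1. The C9 carbinol is made last, by CBS reduction of the spiro 2-methylcyclohexenone that already carries the acetate.
2. The cyclohexenone (the only ring built) comes from an intramolecular aldol condensation of a CH2CHO arm and a CH2C(=O)Et arm on the quaternary cyclopentane carbon.
3. The side-chain C5'–C4' bond comes from a Cu-catalysed coupling of a core tosylate with a Roche-type C4 Grignard reagent, which brings in C2'.
4. The spiro carbon comes from angular alkylation of the dihydronepetalactone enolate; DIBAL and a methoxymethylene Wittig then unfold the lactone into the CH2CHO arm and the C5' alcohol.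
5. The cyclopentane with C1 and C4 (and C6' after hydrogenation) is bought as the chiral-pool lactone nepetalactone; ring order: cyclopentane (given), then cyclohexenone.

Assumption: (4aS,7S,7aR)-nepetalactone (main lactone of commercial catnip oil), 2-(bromomethyl)but-1-ene and (R)-3-bromo-2-methylpropan-1-ol are taken as catalogue compounds.

Locants in the "Why" lines are those of the target: spiro[4.5]decene C1–C10 (C1 bears the side chain, C4 the ring methyl, C5 is spiro, C9 the carbinol); side chain C6' (ring-bound CH) to C1' (CH2OAc). Compounds are numbered in the order they appear in the steps.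

**Step 1**
Reactants: 1 (4aS,7S,7aR)-nepetalactone
Product: 2 (4S,4aR,7S,7aR)-dihydronepetalactone
Conditions: H2 (1 atm), 5% Pd/C, EtOAc, rt
Reagents that add atoms: none
Why: Heterogeneous syn-hydrogenation of the enol-lactone C=C from the convex face of the cis-fused bicycle (the face of H-4a and H-7a) puts the new H cis to H-4a and so sets C6' (4S in lactone numbering).

**Step 2**
Reactants: 2 (4S,4aR,7S,7aR)-dihydronepetalactone; 3 2-(bromomethyl)but-1-ene
Product: 5 (4S,4aR,7S,7aR)-4,7-dimethyl-7a-(2-methylidenebutyl)hexahydrocyclopenta[c]pyran-1(3H)-one, via lithium enolate 4 (not isolated)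
Conditions: LDA, THF, −78 °C; then 3, DMPU, −78 → −20 °C
Reagents that add atoms: none
Why: Angular lactone-enolate alkylation in which the allylic bromide should add on the convex face syn to H-4a (concave face shielded by the pseudo-axial C4-lactone methyl and the cyclopentane fold), keeping the cis ring fusion and fixing C5 with the new arm (future C10) cis to the ring methyl and the carbonyl (future C6) cis to the side chain.

**Step 3**
Reactants: 5 (4S,4aR,7S,7aR)-4,7-dimethyl-7a-(2-methylidenebutyl)hexahydrocyclopenta[c]pyran-1(3H)-one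
Product: 6 (4S,4aR,7S,7aR)-4,7-dimethyl-7a-(2-methylidenebutyl)octahydrocyclopenta[c]pyran-1-ol (lactol, both anomers)
Conditions: DIBAL-H, CH2Cl2, −78 °C; Rochelle salt
Reagents that add atoms: none
Why: DIBAL half-reduction of a lactone stops at the lactol at low temperature, and no stereocentre of the target is touched.

**Step 4**
Reactants: 6 lactol (both anomers)
Product: 7 (2S)-2-[(1R,2R,3S)-2-(2-methoxyethenyl)-3-methyl-2-(2-methylidenebutyl)cyclopentyl]propan-1-ol (E/Z mixture)
Conditions: MeOCH2PPh3Cl, t-BuOK, THF, 0 → 40 °C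
Reagents that add atoms: (methoxymethyl)triphenylphosphonium chloride, COC[P+](c1ccccc1)(c1ccccc1)c1ccccc1.[Cl-]
Why: Wittig methoxymethylenation of the open hydroxy-aldehyde form of the lactol adds C7 as an enol ether (masked CH2CHO) and frees the C5' alcohol; the E/Z ratio is irrelevant.

**Step 5**
Reactants: 7 (2S)-2-[(1R,2R,3S)-2-(2-methoxyethenyl)-3-methyl-2-(2-methylidenebutyl)cyclopentyl]propan-1-ol
Product: 8 (2S)-2-[(1R,2R,3S)-2-(2-methoxyethenyl)-3-methyl-2-(2-methylidenebutyl)cyclopentyl]propyl 4-methylbenzenesulfonate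
Conditions: TsCl, Et3N, DMAP (cat.), CH2Cl2, 0 °C → rt
Reagents that add atoms: p-toluenesulfonyl chloride, Cc1ccc(cc1)S(Cl)(=O)=O
Why: Sulfonylation of the only alcohol under basic conditions that the enol ether tolerates gives the sp3 electrophile for the coupling.

**Step 6**
Reactants: 9 (R)-3-bromo-2-methylpropan-1-ol
Product: 10 (R)-(3-bromo-2-methylpropoxy)(tert-butyl)dimethylsilane
Conditions: TBSCl, imidazole, DMF, rt
Reagents that add atoms: tert-butyldimethylsilyl chloride, CC(C)(C)[Si](C)(C)Cl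
Why: Silyl protection of the primary alcohol so that a Grignard reagent can be made; the stereocentre is untouched.

**Step 7**
Reactants: 10 (R)-(3-bromo-2-methylpropoxy)(tert-butyl)dimethylsilane
Product: 12 (S)-4-[(tert-butyldimethylsilyl)oxy]-3-methylbutan-1-ol, via Grignard reagent 11 (not isolated)
Conditions: Mg, THF, reflux; then (CH2O)n, 0 °C → rt; H2O
Reagents that add atoms: paraformaldehyde (as formaldehyde), C=O
Why: Grignard addition to formaldehyde gives the one-carbon homologue without involving the stereocentre (the descriptor changes only because of CIP priorities).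

**Step 8**
Reactants: 12 (S)-4-[(tert-butyldimethylsilyl)oxy]-3-methylbutan-1-ol
Product: 13 (S)-(4-bromo-2-methylbutoxy)(tert-butyl)dimethylsilane
Conditions: CBr4, PPh3, CH2Cl2, 0 °C
Reagents that add atoms: carbon tetrabromide, BrC(Br)(Br)Br
Why: Appel bromination of a primary alcohol under neutral conditions leaves the TBS ether intact.

**Step 9**
Reactants: 8 (2S)-2-[(1R,2R,3S)-2-(2-methoxyethenyl)-3-methyl-2-(2-methylidenebutyl)cyclopentyl]propyl 4-methylbenzenesulfonate; 13 (S)-(4-bromo-2-methylbutoxy)(tert-butyl)dimethylsilane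
Product: 15 tert-butyl{[(2S,6R)-6-[(1R,2R,3S)-2-(2-methoxyethenyl)-3-methyl-2-(2-methylidenebutyl)cyclopentyl]-2-methylheptyl]oxy}dimethylsilane, via Grignard reagent 14 (not isolated)
Conditions: 13, Mg, THF, 40 °C; then 8, Li2CuCl4 (5 mol %), THF, −40 °C → rt
Reagents that add atoms: none
Why: Copper-catalysed Grignard–tosylate coupling (Fouquet–Schlosser/Kochi) forms C5'–C4' by substitution at the primary carbon, so C2' arrives intact from the building block and C6' is not involved.

**Step 10**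
Reactants: 15 tert-butyl{[(2S,6R)-6-[(1R,2R,3S)-2-(2-methoxyethenyl)-3-methyl-2-(2-methylidenebutyl)cyclopentyl]-2-methylheptyl]oxy}dimethylsilane
Product: 16 2-[(1R,2R,5S)-2-[(2R,6S)-7-hydroxy-6-methylheptan-2-yl]-5-methyl-1-(2-methylidenebutyl)cyclopentyl]acetaldehyde
Conditions: 1 M HCl, THF, 0 °C → rt
Reagents that add atoms: water, O
Why: Acid hydrolysis of the methyl enol ether unveils the C6H2–C7HO arm and the same acid cleaves the primary TBS ether; no stereocentre is affected.

**Step 11**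
Reactants: 16 2-[(1R,2R,5S)-2-[(2R,6S)-7-hydroxy-6-methylheptan-2-yl]-5-methyl-1-(2-methylidenebutyl)cyclopentyl]acetaldehyde
Product: 18 2-[(1S,2R,5S)-2-[(2R,6S)-7-hydroxy-6-methylheptan-2-yl]-5-methyl-1-(2-oxobutyl)cyclopentyl]acetaldehyde, via secondary ozonide 17 (not isolated)
Conditions: O3, CH2Cl2, −78 °C; then PPh3, −78 °C → rt
Reagents that add atoms: ozone, [O-][O+]=O
Why: Ozonolysis of the only C=C bond with reductive work-up turns the 2-methylidenebutyl group into the ethyl ketone arm C10–C9(=O)–C8.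

**Step 12**
Reactants: 18 2-[(1S,2R,5S)-2-[(2R,6S)-7-hydroxy-6-methylheptan-2-yl]-5-methyl-1-(2-oxobutyl)cyclopentyl]acetaldehyde
Product: 20 (2S,6R)-6-[(1R,4S,5S)-4,8-dimethyl-9-oxospiro[4.5]dec-7-en-1-yl]-2-methylheptan-1-ol, via aldol adduct 19 (not isolated)
Conditions: KOH (cat.), MeOH, rt → 50 °C
Reagents that add atoms: none
Why: Intramolecular aldol condensation in which only the C8 enolate of the ethyl ketone attacking the C7 aldehyde can give a six-membered ring, and dehydration gives the conjugated 2-methylcyclohexenone with C5 already fixed.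

**Step 13**
Reactants: 20 (2S,6R)-6-[(1R,4S,5S)-4,8-dimethyl-9-oxospiro[4.5]dec-7-en-1-yl]-2-methylheptan-1-ol
Product: 21 (2S,6R)-6-[(1R,4S,5S)-4,8-dimethyl-9-oxospiro[4.5]dec-7-en-1-yl]-2-methylheptyl acetate
Conditions: Ac2O, pyridine, DMAP (cat.), CH2Cl2, rt
Reagents that add atoms: acetic anhydride, CC(=O)OC(C)=O
Why: Acylation of the only hydroxyl group, done before the reduction so that the C9 alcohol never competes.

**Step 14**
Reactants: 21 (2S,6R)-6-[(1R,4S,5S)-4,8-dimethyl-9-oxospiro[4.5]dec-7-en-1-yl]-2-methylheptyl acetate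
Product: 22 (2S,6R)-6-[(1R,4S,5S,9S)-9-hydroxy-4,8-dimethylspiro[4.5]dec-7-en-1-yl]-2-methylheptyl acetate (CNP0304655.1)
Conditions: (R)-2-methyl-CBS-oxazaborolidine (20 mol %), catecholborane, toluene, −78 °C; MeOH, aq. NaHCO3
Reagents that add atoms: none
Why: Corey–Bakshi–Shibata 1,2-reduction under catalyst control, with alkenyl C8 as the large and C10H2 as the small substituent, so that the (R)-catalyst gives the 9S allylic alcohol while the acetate is untouched.

**Compound list**
1 | (4aS,7S,7aR)-nepetalactone [(4aS,7S,7aR)-4,7-dimethyl-5,6,7,7a-tetrahydrocyclopenta[c]pyran-1(4aH)-one] | O1C=C(C)[C@H]2CC[C@H](C)[C@H]2C1=O | starting material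
2 | (4S,4aR,7S,7aR)-dihydronepetalactone [(4S,4aR,7S,7aR)-4,7-dimethylhexahydrocyclopenta[c]pyran-1(3H)-one] | O1C[C@@H](C)[C@H]2CC[C@H](C)[C@H]2C1=O | intermediate
3 | 2-(bromomethyl)but-1-ene | C=C(CC)CBr | starting material
4 | lithium enolate of 2 (C1=C7a enolate) | O1C[C@@H](C)[C@H]2CC[C@H](C)C2=C1[O-].[Li+] | intermediate (not isolated)
5 | (4S,4aR,7S,7aR)-4,7-dimethyl-7a-(2-methylidenebutyl)hexahydrocyclopenta[c]pyran-1(3H)-one | O1C[C@@H](C)[C@H]2CC[C@H](C)[C@@]2(CC(=C)CC)C1=O | intermediate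
6 | (4S,4aR,7S,7aR)-4,7-dimethyl-7a-(2-methylidenebutyl)octahydrocyclopenta[c]pyran-1-ol (lactol, both anomers) | O1C[C@@H](C)[C@H]2CC[C@H](C)[C@@]2(CC(=C)CC)C1O | intermediate
7 | (2S)-2-[(1R,2R,3S)-2-(2-methoxyethenyl)-3-methyl-2-(2-methylidenebutyl)cyclopentyl]propan-1-ol (E/Z) | OC[C@@H](C)[C@H]1CC[C@H](C)[C@@]1(CC(=C)CC)C=COC | intermediate
8 | (2S)-2-[(1R,2R,3S)-2-(2-methoxyethenyl)-3-methyl-2-(2-methylidenebutyl)cyclopentyl]propyl 4-methylbenzenesulfonate | Cc1ccc(cc1)S(=O)(=O)OC[C@@H](C)[C@H]2CC[C@H](C)[C@@]2(CC(=C)CC)C=COC | intermediate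
9 | (R)-3-bromo-2-methylpropan-1-ol | OC[C@@H](C)CBr | starting material
10 | (R)-(3-bromo-2-methylpropoxy)(tert-butyl)dimethylsilane | CC(C)(C)[Si](C)(C)OC[C@@H](C)CBr | intermediate
11 | (R)-{3-[(tert-butyldimethylsilyl)oxy]-2-methylpropyl}magnesium bromide | CC(C)(C)[Si](C)(C)OC[C@@H](C)C[Mg]Br | intermediate (not isolated)
12 | (S)-4-[(tert-butyldimethylsilyl)oxy]-3-methylbutan-1-ol | CC(C)(C)[Si](C)(C)OC[C@@H](C)CCO | intermediate
13 | (S)-(4-bromo-2-methylbutoxy)(tert-butyl)dimethylsilane | CC(C)(C)[Si](C)(C)OC[C@@H](C)CCBr | intermediate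
14 | (S)-{4-[(tert-butyldimethylsilyl)oxy]-3-methylbutyl}magnesium bromide | CC(C)(C)[Si](C)(C)OC[C@@H](C)CC[Mg]Br | intermediate (not isolated)
15 | tert-butyl{[(2S,6R)-6-[(1R,2R,3S)-2-(2-methoxyethenyl)-3-methyl-2-(2-methylidenebutyl)cyclopentyl]-2-methylheptyl]oxy}dimethylsilane | CC(C)(C)[Si](C)(C)OC[C@@H](C)CCC[C@@H](C)[C@H]1CC[C@H](C)[C@@]1(CC(=C)CC)C=COC | intermediate
16 | 2-[(1R,2R,5S)-2-[(2R,6S)-7-hydroxy-6-methylheptan-2-yl]-5-methyl-1-(2-methylidenebutyl)cyclopentyl]acetaldehyde | OC[C@@H](C)CCC[C@@H](C)[C@H]1CC[C@H](C)[C@@]1(CC(=C)CC)CC=O | intermediate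
17 | secondary ozonide (3-ethyl-1,2,4-trioxolan-3-yl)methyl analogue of 16 | OC[C@@H](C)CCC[C@@H](C)[C@H]1CC[C@H](C)[C@@]1(CC2(CC)OCOO2)CC=O | intermediate (not isolated)
18 | 2-[(1S,2R,5S)-2-[(2R,6S)-7-hydroxy-6-methylheptan-2-yl]-5-methyl-1-(2-oxobutyl)cyclopentyl]acetaldehyde | OC[C@@H](C)CCC[C@@H](C)[C@H]1CC[C@H](C)[C@@]1(CC(=O)CC)CC=O | intermediate
19 | aldol adduct: 7-hydroxy-8-methyl-9-oxo spirodecane precursor of 20 (C7/C8 epimers) | OC[C@@H](C)CCC[C@@H](C)[C@H]1CC[C@H](C)[C@@]12CC(O)C(C)C(=O)C2 | intermediate (not isolated)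
20 | (2S,6R)-6-[(1R,4S,5S)-4,8-dimethyl-9-oxospiro[4.5]dec-7-en-1-yl]-2-methylheptan-1-ol | OC[C@@H](C)CCC[C@@H](C)[C@H]1CC[C@H](C)[C@@]12CC=C(C)C(=O)C2 | intermediate
21 | (2S,6R)-6-[(1R,4S,5S)-4,8-dimethyl-9-oxospiro[4.5]dec-7-en-1-yl]-2-methylheptyl acetate | CC(=O)OC[C@@H](C)CCC[C@@H](C)[C@H]1CC[C@H](C)[C@@]12CC=C(C)C(=O)C2 | intermediate
22 | (2S,6R)-6-[(1R,4S,5S,9S)-9-hydroxy-4,8-dimethylspiro[4.5]dec-7-en-1-yl]-2-methylheptyl acetate | CC(=O)OC[C@@H](C)CCC[C@@H](C)[C@H]1CC[C@H](C)[C@@]12CC=C(C)[C@@H](O)C2 | target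

**Totals**
Total step count: 14. Longest linear sequence: 11 steps (steps 1–5 and 9–14); steps 6–8 are the side branch.

**Three steps most likely to fail**

Step 2 (angular alkylation). The facial preference at the enolate carbon is an argument from ring shape, not a precedent on this exact lactone: the vicinal ring methyl sits on the face the bromide must use, so the selectivity may be low, and O-alkylation is possible. The fallback gives up the bicyclic enolate and lets the bulk of the side chain steer. It sets out from 2: saponification (LiOH, THF–H2O) and silylation of the freed alcohol (TBDPSCl, imidazole; K2CO3–MeOH work-up) give (1R,2R,5S)-2-[(2S)-1-(tert-butyldiphenylsilyloxy)propan-2-yl]-5-methylcyclopentane-1-carboxylic acid F1. Its dianion (LDA, 2.2 equiv, THF–DMPU, −78 °C) is alkylated with 3 on the face away from the α-branched silyloxy side chain, giving (1R,2R,5S)-2-[(2S)-1-(tert-butyldiphenylsilyloxy)propan-2-yl]-5-methyl-1-(2-methylidenebutyl)cyclopentane-1-carboxylic acid F2. TBAF followed by a trace of TsOH closes the lactone, and the route is rejoined at 5.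

Step 9 (Cu-catalysed coupling). The tosylate is β-branched and sits next to a crowded ring, so substitution may be slow and Grignard homocoupling may win. The fallback reverses the polarity so that the hindered partner becomes the nucleophile. It sets out from 8: sodium benzenesulfinate (NaI cat., DMF, 80 °C) gives {(2S)-2-[(1R,2R,3S)-2-(2-methoxyethenyl)-3-methyl-2-(2-methylidenebutyl)cyclopentyl]propyl} phenyl sulfone F3. Deprotonation (n-BuLi, THF–DMPU, −78 °C) and alkylation with the unhindered bromide 13 give the C5'-phenylsulfonyl derivative of 15 (both C5' epimers) F4. Reductive desulfonylation (Mg, MeOH) returns to the route at 15.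

Step 14 (CBS reduction). The catalyst may be mismatched with the substrate, because the C4 methyl can lie over the face of C9=O that must receive hydride. The fallback uses substrate control followed by inversion. It sets out from 21: Luche reduction (NaBH4, CeCl3·7H2O, MeOH, −78 °C) is expected to deliver hydride away from that methyl and give (2S,6R)-6-[(1R,4S,5S,9R)-9-hydroxy-4,8-dimethylspiro[4.5]dec-7-en-1-yl]-2-methylheptyl acetate F5. Mitsunobu inversion with chloroacetic acid (PPh3, DIAD, THF) gives (2S,6R)-6-[(1R,4S,5S,9S)-9-(chloroacetoxy)-4,8-dimethylspiro[4.5]dec-7-en-1-yl]-2-methylheptyl acetate F6. Selective removal of the chloroacetyl group (thiourea, NaHCO3, EtOH), which spares the primary acetate, arrives at 22.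

**Further compounds**
F1 | step 2 | (1R,2R,5S)-2-[(2S)-1-(tert-butyldiphenylsilyloxy)propan-2-yl]-5-methylcyclopentane-1-carboxylic acid | CC(C)(C)[Si](c1ccccc1)(c1ccccc1)OC[C@@H](C)[C@H]1CC[C@H](C)[C@H]1C(=O)O
F2 | step 2 | (1R,2R,5S)-2-[(2S)-1-(tert-butyldiphenylsilyloxy)propan-2-yl]-5-methyl-1-(2-methylidenebutyl)cyclopentane-1-carboxylic acid | CC(C)(C)[Si](c1ccccc1)(c1ccccc1)OC[C@@H](C)[C@H]1CC[C@H](C)[C@@]1(CC(=C)CC)C(=O)O
F3 | step 9 | {(2S)-2-[(1R,2R,3S)-2-(2-methoxyethenyl)-3-methyl-2-(2-methylidenebutyl)cyclopentyl]propyl} phenyl sulfone | O=S(=O)(c1ccccc1)C[C@@H](C)[C@H]2CC[C@H](C)[C@@]2(CC(=C)CC)C=COC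
F4 | step 9 | C5'-phenylsulfonyl derivative of 15 (both C5' epimers) | CC(C)(C)[Si](C)(C)OC[C@@H](C)CCC(S(=O)(=O)c1ccccc1)[C@@H](C)[C@H]2CC[C@H](C)[C@@]2(CC(=C)CC)C=COC
F5 | step 14 | (2S,6R)-6-[(1R,4S,5S,9R)-9-hydroxy-4,8-dimethylspiro[4.5]dec-7-en-1-yl]-2-methylheptyl acetate | CC(=O)OC[C@@H](C)CCC[C@@H](C)[C@H]1CC[C@H](C)[C@@]12CC=C(C)[C@H](O)C2
F6 | step 14 | (2S,6R)-6-[(1R,4S,5S,9S)-9-(chloroacetoxy)-4,8-dimethylspiro[4.5]dec-7-en-1-yl]-2-methylheptyl acetate | CC(=O)OC[C@@H](C)CCC[C@@H](C)[C@H]1CC[C@H](C)[C@@]12CC=C(C)[C@@H](OC(=O)CCl)C2
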